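**Retrosynthetic overview**
1. The target (an achiral flavone) is reached from the 5,7‑dihydroxy‑6‑methoxyflavone 19 by methylation of the free 7‑OH and removal of the 3'‑O‑benzyl group.
2. The strategy rests on ring A (C4a–C5–C6–C7–C8–C8a): C5 and C7 carry oxygen in the acetate pattern and C6 carries an extra methoxyl. The C7–C8 bond is cut, so ring A comes from a vinylogous Claisen closure of the C2‑methyl group of the 3‑(methoxymalonyl)‑6‑aryl‑4‑pyranone 17 onto its own ester.
3. 17 comes from the pyranone‑3‑carboxylic acid 13 and a methoxymalonate half ester by decarboxylative Claisen acylation.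
4. The pyranone (ring C) comes from tert‑butyl acetoacetate and the B‑ring arylpropioloyl chloride by C‑acylation and 6‑endo‑dig oxa‑Michael closure.
5. Ring B is bought as 2,6‑dimethoxyphenol and elaborated (benzylation, formylation, bromination, methoxylation, Corey–Fuchs/CO2). Ring order: B (bought), then C, then A last.

Key step: step 11

Remark: the target has no stereocentre, so "single enantiomer" means the one achiral compound. Compounds 17 and 18 are racemic at a carbon that ends as the sp2 C6.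

**Step 1**
Reactants: 1 2,6‑dimethoxyphenol
Product: 2 2‑(benzyloxy)‑1,3‑dimethoxybenzene
Conditions: BnBr, K2CO3, DMF, rt
Reagents that add atoms: benzyl bromide, BrCc1ccccc1
Why: Williamson ether synthesis on the phenoxide; benzyl is chosen because it should survive base, TFA and amide bases and leave at the end by hydrogenolysis.

**Step 2**
Reactants: 2 2‑(benzyloxy)‑1,3‑dimethoxybenzene
Product: 3 3‑(benzyloxy)‑2,4‑dimethoxybenzaldehyde
Conditions: POCl3, DMF, 80 °C; then aq. NaOAc
Reagents that add atoms: N,N‑dimethylformamide, CN(C)C=O; water, O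
Why: Vilsmeier–Haack formylation should go to C4, which is ortho to one methoxyl and para to the other, as it does in 1,2,3‑trimethoxybenzene, whereas C5 is activated only by the twisted central ether.

**Step 3**
Reactants: 3 3‑(benzyloxy)‑2,4‑dimethoxybenzaldehyde
Product: 4 3‑(benzyloxy)‑5‑bromo‑2,4‑dimethoxybenzaldehyde
Conditions: NBS, MeCN, rt, dark
Reagents that add atoms: N‑bromosuccinimide, O=C1CCC(=O)N1Br
Why: electrophilic aromatic bromination should take C5 only, since it is ortho to the 4‑methoxyl, para to the 2‑methoxyl and meta to the formyl group, while C6 is ortho to the deactivating formyl group.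

**Step 4**
Reactants: 4 3‑(benzyloxy)‑5‑bromo‑2,4‑dimethoxybenzaldehyde
Product: 5 3‑(benzyloxy)‑2,4,5‑trimethoxybenzaldehyde
Conditions: NaOMe (5 equiv), CuBr (10 mol%), DMF–MeOH, 100 °C
Reagents that add atoms: sodium methoxide, [Na+].[O-]C
Why: copper‑catalysed Ullmann‑type methoxylation of the aryl bromide; the aldehyde has no α‑hydrogen, and any SNAr exchange at the 2‑ and 4‑methoxyls by methoxide is degenerate.

**Step 5**
Reactants: 5 3‑(benzyloxy)‑2,4,5‑trimethoxybenzaldehyde
Product: 6 3‑(benzyloxy)‑1‑(2,2‑dibromoethenyl)‑2,4,5‑trimethoxybenzene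
Conditions: CBr4, PPh3, CH2Cl2, 0 °C
Reagents that add atoms: carbon tetrabromide, BrC(Br)(Br)Br
Why: first stage of the Corey–Fuchs homologation, a Wittig‑type dibromo‑olefination that works well on electron‑rich aryl aldehydes.

**Step 6**
Reactants: 6 3‑(benzyloxy)‑1‑(2,2‑dibromoethenyl)‑2,4,5‑trimethoxybenzene
Product: 8 3‑[3‑(benzyloxy)‑2,4,5‑trimethoxyphenyl]prop‑2‑ynoic acid, via lithium arylacetylide 7 (not isolated)
Conditions: n‑BuLi (2.2 equiv), THF, −78 °C; then CO2; 1 M HCl
Reagents that add atoms: carbon dioxide, O=C=O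
Why: second stage of the Corey–Fuchs reaction (Br/Li exchange and elimination to the lithium acetylide) followed by carboxylation; at −78 °C the benzyl ether should not be metalated.

**Step 7**
Reactants: 8 3‑[3‑(benzyloxy)‑2,4,5‑trimethoxyphenyl]prop‑2‑ynoic acid; 9 tert‑butyl 3‑oxobutanoate (tert‑butyl acetoacetate)
Product: 12 tert‑butyl 6‑[3‑(benzyloxy)‑2,4,5‑trimethoxyphenyl]‑2‑methyl‑4‑oxo‑4H‑pyran‑3‑carboxylate, via arylpropioloyl chloride 10 (not isolated), via C‑acylated ynone keto ester 11 (not isolated)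
Conditions: (COCl)2, cat. DMF, CH2Cl2, 0 °C to rt, evaporate; 9 (2 equiv), i‑PrMgCl (2 equiv), THF, 0 °C, then 10, −20 °C to rt; aq. NH4Cl; crude 11, K2CO3, acetone, rt
Reagents that add atoms: none
Why: C‑acylation of the chelated magnesium enolate of a β‑keto ester by an acid chloride, then 6‑endo‑dig oxa‑Michael closure of the enolised ynone through the acetyl oxygen, which is the only ketone enol oxygen present, so methyl must end at C2 and the ester at C3 of the γ‑pyranone.

**Step 8**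
Reactants: 12 tert‑butyl 6‑[3‑(benzyloxy)‑2,4,5‑trimethoxyphenyl]‑2‑methyl‑4‑oxo‑4H‑pyran‑3‑carboxylate
Product: 13 6‑[3‑(benzyloxy)‑2,4,5‑trimethoxyphenyl]‑2‑methyl‑4‑oxo‑4H‑pyran‑3‑carboxylic acid
Conditions: TFA–CH2Cl2 (1:4), 0 °C to rt
Reagents that add atoms: none
Why: acidolysis of the tert‑butyl ester with loss of isobutene avoids hydroxide, which would open the pyranone; the benzyl ether and methyl ethers should tolerate short exposure to TFA at rt.

**Step 9**
Reactants: 14 dimethyl 2‑methoxymalonate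
Product: 15 potassium 2,3‑dimethoxy‑3‑oxopropanoate (potassium methyl methoxymalonate)
Conditions: KOH (1.0 equiv), MeOH, 0 °C to rt
Reagents that add atoms: potassium hydroxide, [K+].[OH-]
Why: mono‑saponification of a symmetrical malonate with one equivalent of hydroxide; the carboxylate formed deactivates the second ester toward hydrolysis.

**Step 10**
Reactants: 13 6‑[3‑(benzyloxy)‑2,4,5‑trimethoxyphenyl]‑2‑methyl‑4‑oxo‑4H‑pyran‑3‑carboxylic acid; 15 potassium 2,3‑dimethoxy‑3‑oxopropanoate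
Product: 17 methyl 3‑{6‑[3‑(benzyloxy)‑2,4,5‑trimethoxyphenyl]‑2‑methyl‑4‑oxo‑4H‑pyran‑3‑yl}‑2‑methoxy‑3‑oxopropanoate (racemic), via acyl imidazolide 16 (not isolated)
Conditions: CDI, THF, rt; then 15 (2.5 equiv), MgCl2, Et3N, MeCN, rt to 45 °C; aq. citric acid
Reagents that add atoms: none
Why: Masamune–Brooks decarboxylative Claisen acylation of a magnesium malonate half ester by an acyl imidazolide; the near‑neutral conditions should neither deprotonate the C2‑methyl group irreversibly nor open the pyranone.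

**Step 11**
Reactants: 17 methyl 3‑{6‑[3‑(benzyloxy)‑2,4,5‑trimethoxyphenyl]‑2‑methyl‑4‑oxo‑4H‑pyran‑3‑yl}‑2‑methoxy‑3‑oxopropanoate
Product: 19 2‑[3‑(benzyloxy)‑2,4,5‑trimethoxyphenyl]‑5,7‑dihydroxy‑6‑methoxy‑4H‑chromen‑4‑one, via chromene‑4,5,7‑trione 18 (not isolated)
Conditions: LDA (3.2 equiv), THF (0.02 M), −78 °C, then 0 °C to rt; 1 M HCl
Reagents that add atoms: none
Why: Proposed new method: the first equivalent of LDA removes the C–H between ketone and ester and the second removes a proton of the C2‑methyl group, which is vinylogous to the pyranone C4 carbonyl, so that the exocyclic carbon of the dienolate attacks the ester carbonyl, methoxide leaves to form the C7–C8 bond, and the cyclic triketone 18 enolises irreversibly to the aromatic 5,7‑diolate. The closest known reactions are the base‑mediated Claisen cyclisation of 3,5,7‑triketo esters to acylphloroglucinols and the acylation of lithiated 2‑methyl‑4‑pyranones by esters at the methyl carbon. Ring A closes in a 6‑(enolendo)‑exo‑trig mode, which the enolate rules allow, and the cis placement of methyl and acyl on the pyranone C2=C3 bond holds the two ends within reach. No stereocentre is formed, because the racemic CH(OMe) carbon of 17 becomes the sp2 C6. The step needs C‑attack of the methyl dienolate on the ester in preference to pyranone ring opening and intermolecular condensation; a non‑nucleophilic amide base, dilution and the six‑membered reach of the tethered ester should secure this, and because the O1–C8a bond is never broken the methoxyl can only end at C6 and not at C8. Lithium bridging between the side‑chain enolate oxygen and the α‑methoxyl is expected to hold the ester carbon on the ring side of the enolate, which is the geometry closure requires.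

**Step 12**
Reactants: 19 2‑[3‑(benzyloxy)‑2,4,5‑trimethoxyphenyl]‑5,7‑dihydroxy‑6‑methoxy‑4H‑chromen‑4‑one
Product: 20 2‑[3‑(benzyloxy)‑2,4,5‑trimethoxyphenyl]‑5‑hydroxy‑6,7‑dimethoxy‑4H‑chromen‑4‑one
Conditions: MeI (1.1 equiv), K2CO3 (1.2 equiv), acetone, rt
Reagents that add atoms: iodomethane, CI
Why: Williamson O‑methylation should be selective for the 7‑OH, since the 5‑OH is held in a hydrogen bond to the C4 carbonyl and is much less acidic and nucleophilic.

**Step 13**
Reactants: 20 2‑[3‑(benzyloxy)‑2,4,5‑trimethoxyphenyl]‑5‑hydroxy‑6,7‑dimethoxy‑4H‑chromen‑4‑one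
Product: 21 psiadiarabicin, 5‑hydroxy‑2‑(3‑hydroxy‑2,4,5‑trimethoxyphenyl)‑6,7‑dimethoxy‑4H‑chromen‑4‑one
Conditions: H2 (1 atm), 10% Pd/C, EtOAc–MeOH, rt
Reagents that add atoms: none
Why: catalytic hydrogenolysis of the benzyl aryl ether; the flavone C2=C3 bond and the chelated carbonyl should not be reduced at 1 atm and rt.

**Compound list**
1 | 2,6‑dimethoxyphenol | COc1cccc(OC)c1O | starting material
2 | 2‑(benzyloxy)‑1,3‑dimethoxybenzene | COc1cccc(OC)c1OCc1ccccc1 | intermediate
3 | 3‑(benzyloxy)‑2,4‑dimethoxybenzaldehyde | O=Cc1ccc(OC)c(OCc2ccccc2)c1OC | intermediate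
4 | 3‑(benzyloxy)‑5‑bromo‑2,4‑dimethoxybenzaldehyde | O=Cc1cc(Br)c(OC)c(OCc2ccccc2)c1OC | intermediate
5 | 3‑(benzyloxy)‑2,4,5‑trimethoxybenzaldehyde | O=Cc1cc(OC)c(OC)c(OCc2ccccc2)c1OC | intermediate
6 | 3‑(benzyloxy)‑1‑(2,2‑dibromoethenyl)‑2,4,5‑trimethoxybenzene | BrC(Br)=Cc1cc(OC)c(OC)c(OCc2ccccc2)c1OC | intermediate
7 | lithium [3‑(benzyloxy)‑2,4,5‑trimethoxyphenyl]acetylide | [Li]C#Cc1cc(OC)c(OC)c(OCc2ccccc2)c1OC | intermediate
8 | 3‑[3‑(benzyloxy)‑2,4,5‑trimethoxyphenyl]prop‑2‑ynoic acid | OC(=O)C#Cc1cc(OC)c(OC)c(OCc2ccccc2)c1OC | intermediate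
9 | tert‑butyl 3‑oxobutanoate | CC(=O)CC(=O)OC(C)(C)C | starting material
10 | 3‑[3‑(benzyloxy)‑2,4,5‑trimethoxyphenyl]prop‑2‑ynoyl chloride | ClC(=O)C#Cc1cc(OC)c(OC)c(OCc2ccccc2)c1OC | intermediate
11 | tert‑butyl 2‑acetyl‑5‑[3‑(benzyloxy)‑2,4,5‑trimethoxyphenyl]‑3‑oxopent‑4‑ynoate (drawn as the triketo form, enolised in fact) | CC(=O)C(C(=O)OC(C)(C)C)C(=O)C#Cc1cc(OC)c(OC)c(OCc2ccccc2)c1OC | intermediate
12 | tert‑butyl 6‑[3‑(benzyloxy)‑2,4,5‑trimethoxyphenyl]‑2‑methyl‑4‑oxo‑4H‑pyran‑3‑carboxylate | Cc1oc(-c2cc(OC)c(OC)c(OCc3ccccc3)c2OC)cc(=O)c1C(=O)OC(C)(C)C | intermediate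
13 | 6‑[3‑(benzyloxy)‑2,4,5‑trimethoxyphenyl]‑2‑methyl‑4‑oxo‑4H‑pyran‑3‑carboxylic acid | Cc1oc(-c2cc(OC)c(OC)c(OCc3ccccc3)c2OC)cc(=O)c1C(=O)O | intermediate
14 | dimethyl 2‑methoxymalonate | COC(C(=O)OC)C(=O)OC | starting material
15 | potassium 2,3‑dimethoxy‑3‑oxopropanoate | COC(C(=O)OC)C(=O)[O-].[K+] | intermediate
16 | {6‑[3‑(benzyloxy)‑2,4,5‑trimethoxyphenyl]‑2‑methyl‑4‑oxo‑4H‑pyran‑3‑yl}(1H‑imidazol‑1‑yl)methanone | Cc1oc(-c2cc(OC)c(OC)c(OCc3ccccc3)c2OC)cc(=O)c1C(=O)n1ccnc1 | intermediate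
17 | methyl 3‑{6‑[3‑(benzyloxy)‑2,4,5‑trimethoxyphenyl]‑2‑methyl‑4‑oxo‑4H‑pyran‑3‑yl}‑2‑methoxy‑3‑oxopropanoate (racemic) | COC(=O)C(OC)C(=O)c1c(C)oc(-c2cc(OC)c(OC)c(OCc3ccccc3)c2OC)cc1=O | intermediate
18 | 2‑[3‑(benzyloxy)‑2,4,5‑trimethoxyphenyl]‑6‑methoxy‑6H‑chromene‑4,5,7(8H)‑trione (racemic, present as its lithium enolate) | COC1C(=O)Cc2oc(-c3cc(OC)c(OC)c(OCc4ccccc4)c3OC)cc(=O)c2C1=O | intermediate
19 | 2‑[3‑(benzyloxy)‑2,4,5‑trimethoxyphenyl]‑5,7‑dihydroxy‑6‑methoxy‑4H‑chromen‑4‑one | COc1c(O)cc2oc(-c3cc(OC)c(OC)c(OCc4ccccc4)c3OC)cc(=O)c2c1O | intermediate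
20 | 2‑[3‑(benzyloxy)‑2,4,5‑trimethoxyphenyl]‑5‑hydroxy‑6,7‑dimethoxy‑4H‑chromen‑4‑one | COc1cc2oc(-c3cc(OC)c(OC)c(OCc4ccccc4)c3OC)cc(=O)c2c(O)c1OC | intermediate
21 | psiadiarabicin (achiral) | COc1cc(-c2cc(=O)c3c(O)c(OC)c(OC)cc3o2)c(OC)c(O)c1OC | target

**Step count**
Total steps: 13. Longest linear sequence: 12 (steps 1–8 and 10–13; step 9 is a one‑step side branch).

**Steps most likely to fail**

1. Step 11 (proposed new method). Deprotonation may stop at the mono‑enolate. Attack on the ester, which is deactivated by conjugation with that enolate, may be slower than pyranone ring opening or intermolecular condensation. The fallback uses known flavone chemistry. It sets out from aldehyde 5 and comes back to the route at 20.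
   - Claisen–Schmidt condensation of 5 with commercial 1‑(6‑hydroxy‑2,3,4‑trimethoxyphenyl)ethan‑1‑one (CC(=O)c1c(O)cc(OC)c(OC)c1OC) using KOH in EtOH should give the chalcone (E)‑3‑[3‑(benzyloxy)‑2,4,5‑trimethoxyphenyl]‑1‑(6‑hydroxy‑2,3,4‑trimethoxyphenyl)prop‑2‑en‑1‑one F1.
   - Oxidative cyclisation with catalytic I2 in DMSO at 130 °C should give 2‑[3‑(benzyloxy)‑2,4,5‑trimethoxyphenyl]‑5,6,7‑trimethoxy‑4H‑chromen‑4‑one F2.
   - Chelation‑controlled cleavage of the 5‑methoxyl peri to the carbonyl with MgBr2·OEt2 in MeCN–toluene at 70 °C should give 20, which continues with step 13.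

2. Step 7. The magnesium enolate may add 1,4 to the ynoyl chloride instead of acylating, which would lead to a 2‑pyranone. HCl may add across the electron‑rich alkyne during chloride formation. The fallback avoids the alkyne altogether. It sets out from aldehyde 5 and keto ester 9, replaces steps 5–7, and comes back at 12.
   - Huckin–Weiler aldol addition of the dianion of 9 (NaH, then n‑BuLi, THF, 0 °C) to 5 at −78 °C should give tert‑butyl 5‑[3‑(benzyloxy)‑2,4,5‑trimethoxyphenyl]‑5‑hydroxy‑3‑oxopentanoate F3.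
   - Condensation of the active methylene with N,N‑dimethylacetamide dimethyl acetal (toluene, rt to 80 °C, then PPTS), with displacement of dimethylamine by the δ‑hydroxyl, should give tert‑butyl 2‑[3‑(benzyloxy)‑2,4,5‑trimethoxyphenyl]‑6‑methyl‑4‑oxo‑3,4‑dihydro‑2H‑pyran‑5‑carboxylate F4.
   - Dehydrogenation with DDQ in dioxane at reflux, helped by the electron‑rich benzylic C2–H, should give 12.

3. Step 10. The acyl imidazolide is hindered and is a vinylogous carbonate, so C‑acylation may be slow, and the half ester may decarboxylate to methyl methoxyacetate before the C–C bond forms. The fallback is a direct crossed Claisen. It sets out from acid 13 and comes back at 17.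
   - Oxalyl chloride with catalytic DMF in CH2Cl2 should give 6‑[3‑(benzyloxy)‑2,4,5‑trimethoxyphenyl]‑2‑methyl‑4‑oxo‑4H‑pyran‑3‑carbonyl chloride F5.
   - Adding F5 at −78 °C to the lithium enolate of methyl methoxyacetate (COCC(=O)OC, 2.2 equiv, LDA, THF) should give 17 after acidic quench; the second equivalent of enolate takes up the acidic proton of the product.

**Further compounds**
F1 | step 11 | (E)‑3‑[3‑(benzyloxy)‑2,4,5‑trimethoxyphenyl]‑1‑(6‑hydroxy‑2,3,4‑trimethoxyphenyl)prop‑2‑en‑1‑one | COc1cc(O)c(C(=O)/C=C/c2cc(OC)c(OC)c(OCc3ccccc3)c2OC)c(OC)c1OC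
F2 | step 11 | 2‑[3‑(benzyloxy)‑2,4,5‑trimethoxyphenyl]‑5,6,7‑trimethoxy‑4H‑chromen‑4‑one | COc1cc2oc(-c3cc(OC)c(OC)c(OCc4ccccc4)c3OC)cc(=O)c2c(OC)c1OC
F3 | step 7 | tert‑butyl 5‑[3‑(benzyloxy)‑2,4,5‑trimethoxyphenyl]‑5‑hydroxy‑3‑oxopentanoate (racemic) | CC(C)(C)OC(=O)CC(=O)CC(O)c1cc(OC)c(OC)c(OCc2ccccc2)c1OC
F4 | step 7 | tert‑butyl 2‑[3‑(benzyloxy)‑2,4,5‑trimethoxyphenyl]‑6‑methyl‑4‑oxo‑3,4‑dihydro‑2H‑pyran‑5‑carboxylate (racemic) | CC1=C(C(=O)OC(C)(C)C)C(=O)CC(O1)c1cc(OC)c(OC)c(OCc2ccccc2)c1OC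
F5 | step 10 | 6‑[3‑(benzyloxy)‑2,4,5‑trimethoxyphenyl]‑2‑methyl‑4‑oxo‑4H‑pyran‑3‑carbonyl chloride | Cc1oc(-c2cc(OC)c(OC)c(OCc3ccccc3)c2OC)cc(=O)c1C(Cl)=O
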